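**Assumption:** I take the SMILES literally. That means H-8 and H-8′ are anti, so the bicycle is trans-fused and the skeleton is centrosymmetric, with the C-9′ lactol anomer as drawn (assumed to equilibrate and be isolated as drawn). Lignan numbering is used throughout: C-7/C-7′ carry the aryl groups, C-8/C-8′ are the ring-fusion carbons, and C-9/C-9′ are the oxygenated terminal carbons. Ring A is C7–O–C9′ and contains the lactol. Ring B is C7′–O–C9.

## Retrosynthetic overview
1. The target comes from hydrogenolysis of the two benzyl ethers and a final, reversible lactolization of the C-9′ aldehyde onto 7-OH (ring A, the strained trans-fused ring, closed last).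
2. Ring B (the 7′–O–9 ether) comes from an intramolecular Mitsunobu cyclodehydration of an acyclic triol. In that triol C-9′ is masked as a dimethylhydrazone, and the resulting ring is unstrained because ring A is still open.
3. The triol comes from two successive organocatalytic anti-aldol reactions of 4-benzyloxy-3-methoxybenzaldehyde, using opposite proline enantiomers. The first is at C-8 with methyl 4-oxobutanoate, whose ester is the latent C-9′ carbon. The second is at C-8′ after DIBAL converts the resulting lactone into a masked aldehyde.
4. Order of bond and ring formation: C7–C8 pair, then C7′–C8′ pair (both acyclic), then ether ring B, then lactol ring A.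

## Route

**Step 1**
Reactants: 1 (4-(benzyloxy)-3-methoxybenzaldehyde), 2 (methyl 4-oxobutanoate)
Product: 3 ((4S)-4-[(S)-[4-(benzyloxy)-3-methoxyphenyl](hydroxy)methyl]oxolan-2-one)
Conditions: (R)-proline (20 mol %), DMF, 4 °C, slow addition of 2 to excess 1; then NaBH4, MeOH, 0 °C; then TsOH (cat.), CH2Cl2, rt
Reagents that add atoms: none
Why: Enamine-catalysed cross-aldol (anti-selective, proline type) of the aldehyde donor with the aryl aldehyde sets the 7-(S) carbinol and C-8 anti to it (the first stereocentres, set by asymmetric catalysis). In-situ NaBH4 reduction prevents retro-aldol and epimerization, and the diol-ester lactonizes to the γ-lactone. The catalyst enantiomer is chosen to give the (S)-carbinol, on the assumption that (S)-proline gives the (R)-carbinol. If the 7-OH lactone forms instead, it converges on the same lactol in Step 2.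

**Step 2**
Reactants: 3
Product: 4 ((4S)-4-[(S)-[4-(benzyloxy)-3-methoxyphenyl](hydroxy)methyl]oxolan-2-ol, anomeric mixture, in equilibrium with the hydroxy-aldehyde)
Conditions: DIBAL-H (2.2 equiv), CH2Cl2, −78 °C; cold Rochelle-salt quench
Reagents that add atoms: none
Why: Partial reduction of a lactone to a lactol (DIBAL-H, stable aluminium hemiacetalate at −78 °C) unmasks the latent C-9′ aldehyde without touching any stereocentre; the benzylic 7-OH consumes one equivalent of hydride.

**Step 3**
Reactants: 4, 1, 5 (1,1-dimethylhydrazine)
Product: 6 ((2S,3R)-2-[(S)-[4-(benzyloxy)-3-methoxyphenyl](hydroxy)methyl]-3-[(R)-[4-(benzyloxy)-3-methoxyphenyl](hydroxy)methyl]-4-(2,2-dimethylhydrazin-1-ylidene)butan-1-ol)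
Conditions: (S)-proline (30 mol %), 1 (3 equiv), DMF, 4 °C, 48 h; aqueous NaHSO3 wash to remove excess 1; then Me2NNH2, CH2Cl2, MgSO4, rt
Reagents that add atoms: 1,1-dimethylhydrazine, CN(C)N
Why: Enamine (proline) cross-aldol at C-8′ sets the 7′-(R) carbinol and C-8′ anti, with the catalyst enantiomer opposite to Step 1 so that the two halves are related by inversion (the trans-fused, centrosymmetric skeleton), and the hydrazone then masks the aldehyde so it cannot form lactols or undergo retro-aldol. Proposed new method: a lactol (hydroxy-aldehyde ring–chain tautomer) serves as the masked enamine donor toward an electron-rich aryl aldehyde, and the catalyst rather than the resident C-8 stereocentre controls the new anti pair (a catalyst-controlled, mismatched double diastereodifferentiation); mechanistically, lactol ⇌ hydroxy-aldehyde → (E)-enamine → face-selective attack on ArCHO through the proline carboxylic-acid-directed Houk–List transition state. The closest known reactions are proline cross-aldol of aldehydes and lactols as donors in enamine Michael additions.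

**Step 4**
Reactants: 6
Product: 7 ((S)-[4-(benzyloxy)-3-methoxyphenyl][(3S,4R,5R)-5-[4-(benzyloxy)-3-methoxyphenyl]-4-[(2,2-dimethylhydrazin-1-ylidene)methyl]oxolan-3-yl]methanol)
Conditions: Ph3P (1.5 equiv), DIAD (1.5 equiv), THF, 0 °C → rt
Reagents that add atoms: none
Why: Intramolecular Mitsunobu cyclodehydration of a 1,4-diol activates the primary 9-OH and the 7′-OH closes the 5-exo ring, so C-7′ is retained and ring B is formed with no ring strain because ring A is not yet closed; the 7-OH cannot close (oxetane) and the hydrazone holds C-9′ masked.

**Step 5**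
Reactants: 7
Product: 8 ((7S,7′R,8S,8′S,9′R)-4,4′-bis(benzyloxy)-9′-hydroxy-3,3′-dimethoxy-7,9′:7′,9-diepoxylignane)
Conditions: NaIO4 (3 equiv), THF / pH 7 phosphate buffer (1:1), rt
Reagents that add atoms: water, O
Why: Oxidative hydrolysis of an N,N-dimethylhydrazone is a mild unmasking to the aldehyde, which closes onto 7-OH under equilibrium control (hemiacetalization) to give the C-9′ lactol, the only ring closure that introduces strain; no new stereocentre is set except the anomeric one, which equilibrates.

**Step 6**
Reactants: 8
Product: 9 (target, (7S,7′R,8S,8′S,9′R)-4,4′,9′-trihydroxy-3,3′-dimethoxy-7,9′:7′,9-diepoxylignane)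
Conditions: H2 (1 atm), 10% Pd/C, EtOAc, rt, 1–2 h
Reagents that add atoms: none
Why: Hydrogenolysis of the two aryl benzyl ethers frees both phenols and leaves the stereocentres untouched, since the short reaction time avoids cleaving the benzylic ether and lactol.

## Compound list
1 | 4-(benzyloxy)-3-methoxybenzaldehyde | COc1cc(C=O)ccc1OCc1ccccc1 | starting material
2 | methyl 4-oxobutanoate | COC(=O)CCC=O | starting material
3 | (4S)-4-[(S)-aryl(hydroxy)methyl]oxolan-2-one (aryl = 4-OBn-3-OMe-phenyl) | COc1cc([C@@H](O)[C@@H]2COC(=O)C2)ccc1OCc1ccccc1 | intermediate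
4 | (4S)-4-[(S)-aryl(hydroxy)methyl]oxolan-2-ol | COc1cc([C@@H](O)[C@@H]2COC(O)C2)ccc1OCc1ccccc1 | intermediate
5 | 1,1-dimethylhydrazine | CN(C)N | starting material
6 | acyclic triol N,N-dimethylhydrazone | COc1cc([C@@H](O)[C@H](CO)[C@H](C=NN(C)C)[C@@H](O)c2ccc(OCc3ccccc3)c(OC)c2)ccc1OCc1ccccc1 | intermediate
7 | 2,3,4-trisubstituted tetrahydrofuran hydrazone (ring B) | COc1cc([C@@H](O)[C@@H]2CO[C@@H](c3ccc(OCc4ccccc4)c(OC)c3)[C@H]2C=NN(C)C)ccc1OCc1ccccc1 | intermediate
8 | dibenzyl lactol | COc1cc([C@H]2O[C@@H](O)[C@H]3[C@H]2CO[C@H]3c2ccc(OCc4ccccc4)c(OC)c2)ccc1OCc1ccccc1 | intermediate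
9 | (7S,7′R,8S,8′S,9′R)-4,4′,9′-trihydroxy-3,3′-dimethoxy-7,9′:7′,9-diepoxylignane | COc1cc([C@H]2O[C@@H](O)[C@H]3[C@H]2CO[C@H]3c2ccc(O)c(OC)c2)ccc1O | target

**Total steps:** 6. **Longest linear sequence:** 6 (2 → 3 → 4 → 6 → 7 → 8 → 9).

## Three steps most likely to fail
1. **Step 3 (proposed new method):** the lactol donor may be too slow, homo-aldolize, or give poor diastereocontrol against the resident C-8 stereocentre. Fallback (known chemistry): hydrolyse lactone 3 to the hydroxy-acid and protect both OH groups. Couple it to (R)-4-benzyloxazolidin-2-one and carry out an Evans MgCl2/Et3N/TMSCl anti-aldol with 1. Then cleave the auxiliary reductively to the aldehyde level, deprotect, and form the hydrazone to reach 6.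
2. **Step 5:** the trans-fused lactol is strained, so the compound may stay as the open hydroxy-aldehyde or epimerize at C-8′ (C-8′ is α to the aldehyde and sits cis to the 7′-aryl group). Fallback: unmask to the aldehyde, reduce it (NaBH4), and perform a TEMPO/PIDA oxidative lactonization of the 1,4-diol. Then reduce the lactone with DIBAL-H at −78 °C and quench cold to trap the lactol kinetically as its aluminium hemiacetalate. This replaces the equilibrium-controlled closure with a kinetically trapped one.
3. **Step 1:** the electron-rich aryl aldehyde is a poor aldol acceptor, so the yield or ee may be low. Fallback: use an Evans Mg-mediated anti-aldol of the oxazolidinone imide of monomethyl succinate with 1, then LiBH4 reduction and acid lactonization to give 3.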